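(Its constants were drawn at random within sensible limits; the flask was simulated.)

Count reagent first: one target holds two reagent units, one taken up in the first step and one in the second, so the charge caps target at 65.0% of the substrate, and reagent is the limiting reagent, its half-charge being smaller than either partner's or substrate's.

    substrate + reagent → open intermediate (k1 = 0.0051 M⁻¹ s⁻¹)
    reagent + partner → second intermediate (k2 = 0.046 M⁻¹ s⁻¹)
    open intermediate + second intermediate → target (k3 = 0.25 M⁻¹ s⁻¹)
    2 open intermediate → homo product (k4 = 0.16 M⁻¹ s⁻¹)
    substrate + target → side product (k5 = 8.2 × 10⁻⁴ M⁻¹ s⁻¹)

| flask | substrate | partner | reagent | time | remark |
|---|---|---|---|---|---|
| gamma | 0.40 M | 0.440 M | 0.520 M | 5.0 min | a tube with plug flow, the mixed feed as stated, residence time 5.0 min |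
| delta | 0.40 M | 0.440 M (fed, over 5.00 min) | 0.520 M | 5.0 min | a stirred flask in which partner is dosed at a steady rate over 5.00 min without added volume, worked up at 5.0 min |
| zeta | 0.40 M | 0.440 M | 0.520 M | 5.0 min | everything together in a closed stirred flask, run for 5.0 min |
| theta | 0.40 M | 0.440 M | 0.520 M |  | a single well-mixed tank run continuously and read at steady state, 5.0 min in it on average |

- percent here means substrate units held: one homo product or side product counts as two
- where a step has two of a species, its rate is k times that concentration squared, and two are used at each turn
- the stated concentrations are those of everything mixed, before any reaction; amounts are the same in each set-up
- the feed brings no volume worth counting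
- run time (gamma): 5.0 min

- the set-up with the highest amount of target at the outlet or at the end, in percent of the substrate put in ("none" if the first two lie within 2 percentage points) (gamma / delta / zeta / theta / none)
- amount of target at the outlet or at the end, in percent of the substrate put in, gamma
- amount of target at the outlet or at the end, in percent of the substrate put in, delta
- amount of target at the outlet or at the end, in percent of the substrate put in, zeta
- amount of target at the outlet or at the end, in percent of the substrate put in, theta

Reagent stands at a fork. The first and second steps draw on it equally when [partner] equals [substrate] times the ratio of their constants, 0.111. For the charged substrate that is 0.0443 M, the balance level of partner. Above it, reagent goes mainly to second intermediate; below it, open intermediate is made faster than its mate and can pair with itself.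

The first thing you can turn is how partner enters. Mix everything at once, as in zeta or in gamma, whose residence time makes it the same reckoning, and [partner] starts at ten times the balance level. While the two steps share reagent, ln[substrate] moves at that ratio of ln[partner], so by the time partner has come down to balance, substrate has lost 22.5%, which I take as target for both.

Dose partner instead, as in delta, and it arrives at a steady pace and is eaten by the second step; with reagent as charged, feed and second step match at [partner] = 0.0613 M, which is 1.38 times balance, and this matching level climbs as reagent falls. Reagent then falls about evenly, averaging [reagent] charge minus half the partner, and substrate spent gives a ceiling for target of 36.8%, since some open intermediate pairs with itself.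

Run a tank, as in theta, and the steady balance puts [partner] near 0.118 M, with a ceiling of 23.2%. By substrate spent, my choice is delta.

The forecast gave 18% for gamma, 23% for delta, 18% for zeta and 15.8% for theta, and named delta, since dosing “keeps reagent available for substrate”.

The simulation gives 22.8% of target for delta, the highest, against 18.4% for gamma, 18.4% for zeta and 15.8% for theta, so the best set-up is delta. Delta also ends with 11.4% as homo product, against 0.825% in zeta. At 2.50 min delta's [partner] reads 0.0848 M, which is 1.91 times balance, and at 5.00 min it reads 0.163 M, which is 3.68 times balance. A neighbouring delta flask charged with 0.11 M of partner has, with reagent as charged, a matching level of 0.0153 M, lower than balance, and it ends with 11.5% of target and 26.3% of homo product.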